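Numbering: carbocycle C1–C10 (C3 carbinol, C4=C5, C6 lactone carbinol, C7 ring fusion, C8 tiglate carbinol, C10 tertiary carbinol), C11–C13 the methylene-lactone carbons. Enabling feature: C1–C6 with the (Z)-C4=C5 bond and O3 form a 4-oxygenated cyclohexene, and C8=C7–C6–C1–C10=C9 is a 1,5-diene spanning the C1–C6 ring bond.
Retrosynthesis: cut the C8 ester, C11=C13, the C10–O bond (back to C1=C10 via its epoxide), the lactone (O6–C12, then C7–C11); then re-form C1–C6 while cutting C8–C9 ([3,3]) to reach a 1-alkenyl-6-isopropenylcyclohex-2-enol; finally cut the C6–C7 bond to a carvone-derived enone and a 2-silylvinyl anion.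
Forward order: cyclohexene from carvone, ten-membered ring by ring expansion, γ-lactone by C7 alkylation and C6 reduction, then C10 hydration, methylenation, C8 oxidation, acylation, desilylation.
Stereochemistry: C3 from carvone via trans-carveol; C8 by chirality transfer in the chair of the rearrangement; C7 by alkylation on the outer face of the ring enolate; C6 by peripheral hydride (cis lactone); C10 by reagent-controlled epoxidation and hydride opening.

Key step: step 8

Assumption: the structure is read as drawn, (3S,6R,7S,8R,10S) with a cis-fused C6/C7 lactone; names of compounds 13 onward use the numbering above.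
Assumption: the (E)-C1=C10 olefin of the ten-membered intermediates turns through the ring at or below room temperature, so a chiral reagent can choose its face.

Step 1
Reactants: 1 (R)-(−)-carvone
Product: 2 (1R,5R)-cis-carveol
Conditions: NaBH4, CeCl3·7H2O, MeOH, 0 °C
Reagents that add atoms: none
Why: Luche 1,2-reduction; axial hydride delivery to the half-chair with equatorial isopropenyl should give the equatorial 1R alcohol, cis to the isopropenyl group.

Step 2
Reactants: 2 (1R,5R)-cis-carveol
Product: 3 (1S,5R)-trans-carveyl 4-nitrobenzoate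
Conditions: 4-nitrobenzoic acid, PPh3, diisopropyl azodicarboxylate, THF, 0 °C → rt
Reagents that add atoms: 4-nitrobenzoic acid, OC(=O)c1ccc(cc1)[N+](=O)[O-]
Why: Mitsunobu esterification displaces the oxyphosphonium ion by SN2 and inverts C1 to 1S, placing the oxygen trans to the isopropenyl group.

Step 3
Reactants: 3 (1S,5R)-trans-carveyl 4-nitrobenzoate
Product: 4 (1S,5R)-trans-carveol
Conditions: K2CO3 (cat.), MeOH, rt
Reagents that add atoms: none
Why: Base-catalysed transesterification (methanolysis) frees the alcohol without touching the C1 stereocentre.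

Step 4
Reactants: 4 (1S,5R)-trans-carveol
Product: 5 trans-carveol tert-butyldimethylsilyl ether
Conditions: tert-butyldimethylsilyl chloride, imidazole, DMF, rt
Reagents that add atoms: tert-butyldimethylsilyl chloride, CC(C)(C)[Si](C)(C)Cl
Why: Imidazole-promoted silylation; the ether should survive the organometallic, basic and hydride steps that follow.

Step 5
Reactants: 5 trans-carveol tert-butyldimethylsilyl ether
Product: 6 (4S,6R)-4-silyloxy-3-methyl-6-isopropenylcyclohex-2-enone
Conditions: CrO3, 3,5-dimethylpyrazole, CH2Cl2, −20 °C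
Reagents that add atoms: chromium trioxide CrO3, O=[Cr](=O)=O
Why: Allylic C–H oxidation with the CrO3–3,5-dimethylpyrazole complex should convert the ring methylene next to the olefinic CH into the ketone, the other ring allylic position being blocked as its silyl ether and the low temperature sparing the isopropenyl group and the adjacent stereocentre.

Step 6
Reactants: 7 ethynyldimethylphenylsilane
Product: 8 (E)-dimethyl(phenyl)[2-(tributylstannyl)ethenyl]silane
Conditions: Bu3SnH, azobis(isobutyronitrile) (cat.), neat, 90 °C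
Reagents that add atoms: tributyltin hydride, CCCC[SnH](CCCC)CCCC
Why: Radical hydrostannation of the terminal alkyne; the stannyl radical adds to the unsubstituted carbon and reversible addition equilibrates the product to the (E)-1-silyl-2-stannylethene.

Step 7
Reactants: 8 (E)-dimethyl(phenyl)[2-(tributylstannyl)ethenyl]silane; 6 (4S,6R)-4-silyloxy-3-methyl-6-isopropenylcyclohex-2-enone
Product: 11 (1R,4S,6R)-trans-dialkenyl cyclohexenol, via vinyllithium 9 (not isolated), via vinylcerium dichloride 10 (not isolated)
Conditions: n-BuLi, THF, −78 °C; CeCl3, −78 °C; then 6, −78 °C; aq. NH4Cl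
Reagents that add atoms: none
Why: Tin–lithium exchange gives the configurationally stable (E)-vinyllithium, and its cerium derivative should add 1,2 to the enolisable enone (organocerium addition) opposite the neighbouring equatorial isopropenyl group, setting the 1R carbinol with the two alkenyl groups trans.

Step 8
Reactants: 11 (1R,4S,6R)-trans-dialkenyl cyclohexenol
Product: 14 (3S,8R,4Z,1(10)E)-cyclodecadien-6-one, via potassium alkoxide 12 (not isolated), via potassium enolate 13 (not isolated)
Conditions: KH, 18-crown-6, THF, 0 → 40 °C; then AcOH, −78 °C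
Reagents that add atoms: none
Why: KH with 18-crown-6 gives the free potassium alkoxide 12, whose 1,5-diene (C8=C7–C6–C1–C10=C9) undergoes an anionic oxy-Cope [3,3] sigmatropic shift; the closest known reaction type is the oxy-Cope ring expansion of 1-vinyl-6-isopropenylcyclohex-2-enols to germacrane-type (Z,E)-cyclodecadienones. The ten-membered ring closes by ring expansion, not end-to-end cyclisation: C8–C9 forms while the cyclohexene bond C1–C6 breaks, so the six-membered ring grows by four atoms. The shift should run through a chair with the ring bonds C6–C5 and C1–C2 equatorial and the oxido group axial, the only chair open to trans-diequatorial alkenyl groups, and this gives the (E)-C1=C10 olefin. The new stereocentre C8 is set by chirality transfer from C1 (R) and C6 (R): the (E)-silyl group sits equatorial, away from the axial oxido group, and bond formation on that face gives 8R. The (Z)-C4=C5 bond is the unchanged cyclohexene olefin, and enolate 13 forms regiospecifically at C6/C7 and is protonated at C7 by acetic acid. The selectivity needed, chair over boat and equatorial over axial silicon, is secured by the trans alkenyl groups from step 7 and the E vinylsilane from step 6.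

Step 9
Reactants: 14 (3S,8R,4Z,1(10)E)-cyclodecadien-6-one; 15 methyl bromoacetate
Product: 17 (3S,7R,8R)-keto ester, via lithium enolate 16 (not isolated)
Conditions: LDA, THF, −78 °C; then 15, DMPU, −78 → −40 °C
Reagents that add atoms: none
Why: Kinetic deprotonation at C7, the only sp3 α-position, gives the cross-conjugated lithium enolate, which should be alkylated (enolate alkylation with an α-halo ester) on the outer face of the ring because the inner face is covered transannularly; with the C8 silyl group held anti to C6 this places C11 trans to silicon (7R).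

Step 10
Reactants: 17 (3S,7R,8R)-keto ester
Product: 19 (3S,6R,7R,8R)-cis-fused lactone, via hydroxy ester 18 (not isolated)
Conditions: NaBH4, CeCl3·7H2O, MeOH, −78 → 0 °C; then pyridinium p-toluenesulfonate (cat.), CH2Cl2, rt
Reagents that add atoms: none
Why: Luche 1,2-reduction of the enone; hydride should arrive from the ring periphery, anti to ring carbon C8 and past H7 (Felkin–Anh sense), giving the 6R alcohol syn to the C7 acetate arm, and this cis γ-hydroxy ester lactonises under mild acid catalysis.

Step 11
Reactants: 19 (3S,6R,7R,8R)-cis-fused lactone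
Product: 20 (1R,10R)-1,10-epoxy lactone
Conditions: 1,2:4,5-di-O-isopropylidene-β-D-erythro-2,3-hexodiulo-2,6-pyranose (D-fructose-derived Shi ketone, 30 mol %), Oxone (2KHSO5·KHSO4·K2SO4), K2CO3, Bu4NHSO4 (cat.), MeCN/dimethoxymethane/aq. Na2B4O7 buffer, 0 °C
Reagents that add atoms: potassium peroxymonosulfate KHSO5 (active part of Oxone), [K+].OOS(=O)(=O)[O-]
Why: Shi asymmetric epoxidation; the chiral dioxirane should react at the only electron-rich trialkyl E-olefin (C4=C5 is deactivated by two allylic oxygens) and, through its spiro transition state, deliver oxygen to the face giving the (1R,10R)-epoxide, the sense known for E-trisubstituted olefins with the D-fructose ketone.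

Step 12
Reactants: 20 (1R,10R)-1,10-epoxy lactone
Product: 21 (3S,6R,7R,8R,10S)-6,10,12-triol
Conditions: LiEt3BH, THF, 0 °C → rt; then H2O
Reagents that add atoms: none
Why: Hydride opening of the epoxide by SN2 attack at the less substituted C1 (Super-Hydride) leaves the C10–O bond untouched and so gives the 10S tertiary alcohol, while the lactone is reduced to the 6,12-diol in the same operation.

Step 13
Reactants: 21 (3S,6R,7R,8R,10S)-6,10,12-triol
Product: 24 (3S,6R,7R,8R,10S)-10-hydroxy lactone, via hydroxy aldehyde 22 (not isolated), via lactol 23 (not isolated)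
Conditions: 2,2,6,6-tetramethylpiperidin-1-oxyl (TEMPO, cat.), PhI(OAc)2, CH2Cl2, rt
Reagents that add atoms: none
Why: TEMPO/PhI(OAc)2 oxidative lactonisation of a 1,4-diol; the primary alcohol is oxidised selectively to the aldehyde, which closes on O6 to the lactol and is oxidised again to restore the cis lactone, the tertiary C10 hydroxyl being inert.

Step 14
Reactants: 24 (3S,6R,7R,8R,10S)-10-hydroxy lactone
Product: 26 11-(dimethylaminomethyl) lactone, via dilithium alkoxide enolate 25 (not isolated)
Conditions: LDA (2.2 equiv), THF, −78 °C; then Me2N=CH2+ I−, −78 °C → rt; H2O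
Reagents that add atoms: N,N-dimethylmethyleneiminium iodide, C=[N+](C)C.[I-]
Why: Mannich reaction of the lactone enolate with the preformed iminium salt (first half of the Eschenmoser methylenation); the second equivalent of base only deprotonates the C10 hydroxyl, and the C11 configuration is irrelevant.

Step 15
Reactants: 26 11-(dimethylaminomethyl) lactone
Product: 28 α-methylene lactone silane, via trimethylammonium iodide 27 (not isolated)
Conditions: MeI, MeOH, rt; then aq. NaHCO3, EtOAc, rt
Reagents that add atoms: none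
Why: Exhaustive N-methylation makes the amine a leaving group and mild base then effects β-elimination to the exocyclic C11=C13 olefin (Hofmann-type elimination).

Step 16
Reactants: 28 α-methylene lactone silane
Product: 31 (3S,6R,7S,8R,10S)-8,10-diol, via acetoxysilane 29 (not isolated), via acetoxysilyl ether 30 (not isolated)
Conditions: Hg(OAc)2, AcOOH, AcOH, rt
Reagents that add atoms: peracetic acid, CC(=O)OO
Why: Fleming–Tamao oxidation; mercuridesilylation removes the phenyl group and the peracid-induced 1,2-shift of C8 from silicon to oxygen occurs with retention, giving the 8R alcohol, while the remaining olefins are electron-poor or flanked by two allylic oxygens and should resist the electrophiles.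

Step 17
Reactants: 31 (3S,6R,7S,8R,10S)-8,10-diol; 32 tigloyl chloride
Product: 33 3-O-silyl 8-tiglate
Conditions: Et3N, 4-(dimethylamino)pyridine (cat.), CH2Cl2, 0 °C → rt
Reagents that add atoms: none
Why: Acylation under nucleophilic catalysis by 4-(dimethylamino)pyridine should esterify the only free secondary hydroxyl, since the tertiary C10 hydroxyl does not react and O3 is silylated.

Step 18
Reactants: 33 3-O-silyl 8-tiglate
Product: 34 target CNP0137971.1
Conditions: HF·pyridine, THF, 0 °C → rt
Reagents that add atoms: none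
Why: Fluoride-mediated cleavage of the silyl ether under weakly acidic conditions should spare the α-methylene lactone, the tiglate and the tertiary alcohol.

Compound list
1 | (R)-(−)-carvone, (5R)-2-methyl-5-(prop-1-en-2-yl)cyclohex-2-en-1-one | CC(=C)[C@@H]1CC=C(C)C(=O)C1 | starting material
2 | (1R,5R)-2-methyl-5-(prop-1-en-2-yl)cyclohex-2-en-1-ol (cis-carveol) | CC(=C)[C@H]1C[C@@H](O)C(C)=CC1 | intermediate
3 | (1S,5R)-2-methyl-5-(prop-1-en-2-yl)cyclohex-2-en-1-yl 4-nitrobenzoate (trans) | CC(=C)[C@H]1C[C@H](OC(=O)c2ccc(cc2)[N+](=O)[O-])C(C)=CC1 | intermediate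
4 | (1S,5R)-2-methyl-5-(prop-1-en-2-yl)cyclohex-2-en-1-ol (trans-carveol) | CC(=C)[C@H]1C[C@H](O)C(C)=CC1 | intermediate
5 | tert-butyl(dimethyl){[(1S,5R)-2-methyl-5-(prop-1-en-2-yl)cyclohex-2-en-1-yl]oxy}silane | CC(=C)[C@H]1C[C@H](O[Si](C)(C)C(C)(C)C)C(C)=CC1 | intermediate
6 | (4S,6R)-4-[(tert-butyldimethylsilyl)oxy]-3-methyl-6-(prop-1-en-2-yl)cyclohex-2-en-1-one (silyloxy and isopropenyl trans) | CC(=C)[C@H]1C[C@H](O[Si](C)(C)C(C)(C)C)C(C)=CC1=O | intermediate
7 | ethynyldimethylphenylsilane | C#C[Si](C)(C)c1ccccc1 | starting material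
8 | (E)-dimethyl(phenyl)[2-(tributylstannyl)ethenyl]silane | CCCC[Sn](CCCC)(CCCC)/C=C/[Si](C)(C)c1ccccc1 | intermediate
9 | [(E)-2-(dimethylphenylsilyl)ethenyl]lithium | [Li]/C=C/[Si](C)(C)c1ccccc1 | intermediate
10 | dichloro[(E)-2-(dimethylphenylsilyl)ethenyl]cerium | Cl[Ce](Cl)/C=C/[Si](C)(C)c1ccccc1 | intermediate
11 | (1R,4S,6R)-4-[(tert-butyldimethylsilyl)oxy]-1-[(E)-2-(dimethylphenylsilyl)ethenyl]-3-methyl-6-(prop-1-en-2-yl)cyclohex-2-en-1-ol (alkenyl groups trans, hydroxyl cis to isopropenyl) | CC(=C)[C@H]1C[C@H](O[Si](C)(C)C(C)(C)C)C(C)=C[C@]1(O)/C=C/[Si](C)(C)c2ccccc2 | intermediate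
12 | potassium alkoxide of 11 | CC(=C)[C@H]1C[C@H](O[Si](C)(C)C(C)(C)C)C(C)=C[C@]1([O-])/C=C/[Si](C)(C)c2ccccc2.[K+] | intermediate
13 | potassium C6-enolate of 14 (C5 and C8 trans across C6=C7; 3S,8R; 4Z,1(10)E) | [K+].C1[C@@H]([Si](C)(C)c2ccccc2)/C=C([O-])/C=C(C)\[C@@H](O[Si](C)(C)C(C)(C)C)C/C=C1\C | intermediate
14 | (3S,8R,4Z,1(10)E)-3-[(tert-butyldimethylsilyl)oxy]-8-(dimethylphenylsilyl)-4,10-dimethylcyclodeca-1(10),4-dien-6-one | C1C(=O)/C=C(C)\[C@@H](O[Si](C)(C)C(C)(C)C)C/C=C(\C)C[C@H]1[Si](C)(C)c2ccccc2 | intermediate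
15 | methyl bromoacetate | COC(=O)CBr | starting material
16 | lithium C6-enolate of 14 (same geometry as 13) | [Li+].C1[C@@H]([Si](C)(C)c2ccccc2)/C=C([O-])/C=C(C)\[C@@H](O[Si](C)(C)C(C)(C)C)C/C=C1\C | intermediate
17 | methyl 2-[(3S,7R,8R,4Z,1(10)E)-3-silyloxy-8-(dimethylphenylsilyl)-4,10-dimethyl-6-oxocyclodeca-1(10),4-dien-7-yl]acetate (C11 trans to silicon) | COC(=O)C[C@@H]1C(=O)/C=C(C)\[C@@H](O[Si](C)(C)C(C)(C)C)C/C=C(\C)C[C@H]1[Si](C)(C)c2ccccc2 | intermediate
18 | (3S,6R,7R,8R)-6-hydroxy ester (O6 syn to the C7 acetate arm) | COC(=O)C[C@@H]1[C@H](O)/C=C(C)\[C@@H](O[Si](C)(C)C(C)(C)C)C/C=C(\C)C[C@H]1[Si](C)(C)c2ccccc2 | intermediate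
19 | (3S,6R,7R,8R,4Z,1(10)E)-3-silyloxy-8-(dimethylphenylsilyl)-6,12-olide, cis-fused γ-lactone | C1C(=O)O[C@@H]2/C=C(/C)[C@@H](O[Si](C)(C)C(C)(C)C)C/C=C(\C)C[C@@H]([Si](C)(C)c3ccccc3)[C@H]12 | intermediate
20 | (1R,3S,6R,7R,8R,10R)-1,10-epoxide of 19 | C1C(=O)O[C@@H]2/C=C(/C)[C@@H](O[Si](C)(C)C(C)(C)C)C[C@H]3O[C@]3(C)C[C@@H]([Si](C)(C)c4ccccc4)[C@H]12 | intermediate
21 | (3S,6R,7R,8R,10S)-3-silyloxy-8-(dimethylphenylsilyl)-cyclodec-4-ene-6,10-diol bearing a 2-hydroxyethyl group at C7 (6,10,12-triol) | OCC[C@@H]1[C@H](O)/C=C(C)\[C@@H](O[Si](C)(C)C(C)(C)C)CC[C@](C)(O)C[C@H]1[Si](C)(C)c2ccccc2 | intermediate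
22 | 12-aldehyde of 21 (6,10-diol) | O=CC[C@@H]1[C@H](O)/C=C(C)\[C@@H](O[Si](C)(C)C(C)(C)C)CC[C@](C)(O)C[C@H]1[Si](C)(C)c2ccccc2 | intermediate
23 | 6,12-lactol of 22 (C12 epimers) | C1C(O)O[C@@H]2/C=C(/C)[C@@H](O[Si](C)(C)C(C)(C)C)CC[C@](C)(O)C[C@@H]([Si](C)(C)c3ccccc3)[C@H]12 | intermediate
24 | (3S,6R,7R,8R,10S)-10-hydroxy-3-silyloxy-8-(dimethylphenylsilyl)-6,12-olide | C1C(=O)O[C@@H]2/C=C(/C)[C@@H](O[Si](C)(C)C(C)(C)C)CC[C@](C)(O)C[C@@H]([Si](C)(C)c3ccccc3)[C@H]12 | intermediate
25 | dilithium C10-alkoxide lactone enolate of 24 | [Li+].[Li+].C1=C([O-])O[C@@H]2/C=C(/C)[C@@H](O[Si](C)(C)C(C)(C)C)CC[C@](C)([O-])C[C@@H]([Si](C)(C)c3ccccc3)[C@H]12 | intermediate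
26 | 11-(dimethylaminomethyl) derivative of 24 (C11 epimers) | CN(C)CC1C(=O)O[C@@H]2/C=C(/C)[C@@H](O[Si](C)(C)C(C)(C)C)CC[C@](C)(O)C[C@@H]([Si](C)(C)c3ccccc3)[C@H]12 | intermediate
27 | trimethylammonium iodide of 26 | [I-].C[N+](C)(C)CC1C(=O)O[C@@H]2/C=C(/C)[C@@H](O[Si](C)(C)C(C)(C)C)CC[C@](C)(O)C[C@@H]([Si](C)(C)c3ccccc3)[C@H]12 | intermediate
28 | (3S,6R,7R,8R,10S)-10-hydroxy-3-silyloxy-8-(dimethylphenylsilyl)-11(13)-en-6,12-olide | C=C1C(=O)O[C@@H]2/C=C(/C)[C@@H](O[Si](C)(C)C(C)(C)C)CC[C@](C)(O)C[C@@H]([Si](C)(C)c3ccccc3)[C@H]12 | intermediate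
29 | C8 acetoxydimethylsilane from 28 | C=C1C(=O)O[C@@H]2/C=C(/C)[C@@H](O[Si](C)(C)C(C)(C)C)CC[C@](C)(O)C[C@@H]([Si](C)(C)OC(C)=O)[C@H]12 | intermediate
30 | C8 acetoxydimethylsilyl ether (silicon-to-oxygen shift product) | C=C1C(=O)O[C@@H]2/C=C(/C)[C@@H](O[Si](C)(C)C(C)(C)C)CC[C@](C)(O)C[C@@H](O[Si](C)(C)OC(C)=O)[C@H]12 | intermediate
31 | (3S,6R,7S,8R,10S)-8,10-dihydroxy-3-silyloxy-11(13)-en-6,12-olide | C=C1C(=O)O[C@@H]2/C=C(/C)[C@@H](O[Si](C)(C)C(C)(C)C)CC[C@](C)(O)C[C@@H](O)[C@H]12 | intermediate
32 | tigloyl chloride, (E)-2-methylbut-2-enoyl chloride | C/C=C(\C)C(=O)Cl | starting material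
33 | 3-O-tert-butyldimethylsilyl ether of the target (8-tiglate) | C=C1C(=O)O[C@@H]2/C=C(/C)[C@@H](O[Si](C)(C)C(C)(C)C)CC[C@](C)(O)C[C@@H](OC(=O)/C(C)=C/C)[C@H]12 | intermediate
34 | CNP0137971.1, (3S,6R,7S,8R,10S)-3,10-dihydroxy-8-tigloyloxy-(4Z)-germacra-4,11(13)-dien-6,12-olide | C=C1C(=O)O[C@@H]2/C=C(/C)[C@@H](O)CC[C@](C)(O)C[C@@H](OC(=O)/C(C)=C/C)[C@H]12 | target

Total step count: 18. Longest linear sequence: 17 steps (steps 1–5 and 7–18 from carvone); step 6 is a one-step branch.

Steps most likely to fail

Step 11. The chiral dioxirane may face a ring that presents mainly the other face of the C1=C10 olefin (mismatched case), so oxygen transfer becomes slow and face selection poor. The fallback leaves the epoxide/hydride sequence and hydrates the olefin by hydrogen-atom transfer. It sets out from lactone 19, which with Co(acac)2, PhSiH3 and O2 in THF (Mukaiyama hydration) should be converted, lactone untouched, directly into hydroxy lactone 24, where the route is rejoined; steps 12 and 13 fall away. The tertiary C10 radical is no longer tied to the planar orientation of an E-olefin, and the C10 epimers would be separated at this stage. No compound outside the list arises on this path (F0).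

Step 9. Deprotonation of ketone 14 may give both enolate geometries, or the enolate may relax to a ring conformer with the other face open, so facial selectivity in the alkylation erodes. The fallback generates the enolate by the rearrangement itself instead of by deprotonation. It sets out from carbinol 11, which is rearranged as in step 8, but enolate 13 is quenched with Me3SiCl/Et3N at −78 °C to give trimethylsilyl enol ether F1 with the enolate geometry fixed by the chair. MeLi in THF then releases lithium enolate 16 as a single geometric isomer, which is alkylated with 15 and comes back to the route at keto ester 17.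

Step 5. The oxidant may attack the other allylic positions (the silyloxy-bearing CH, the isopropenyl group) or over-oxidise, and the isopropenyl double bond may move into conjugation with the new ketone. The fallback replaces C–H oxidation by an epoxide-based 1,3-transposition and sets out from silyl ether 5. m-CPBA/NaHCO3 should epoxidise the more electron-rich ring olefin to epoxide F2. PhSeNa (from PhSeSePh and NaBH4, EtOH) opens it at the secondary carbon to hydroxy selenide F3. H2O2 oxidation and syn-elimination of the selenoxide, which can only go toward the ring methylene, gives tertiary allylic alcohol F4. Pyridinium chlorochromate, C5H5NH[CrO3Cl], then effects the oxidative 1,3-transposition (Dauben oxidation) and comes back to the route at enone 6.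

Further compounds
F0 | step 11 | none | none
F1 | step 9 | trimethylsilyl enol ether of 14 (C6–O–SiMe3, C5 and C8 trans across C6=C7) | C1[C@@H]([Si](C)(C)c2ccccc2)/C=C(O[Si](C)(C)C)/C=C(C)\[C@@H](O[Si](C)(C)C(C)(C)C)C/C=C1\C
F2 | step 5 | 2,3-epoxide of silyl ether 5 (ring epoxide, either face) | CC(=C)[C@H]1C[C@H](O[Si](C)(C)C(C)(C)C)C2(C)OC2C1
F3 | step 5 | 2-hydroxy-3-(phenylselanyl) derivative of 5 (tertiary alcohol, secondary selenide) | CC(=C)[C@H]1C[C@H](O[Si](C)(C)C(C)(C)C)C(C)(O)C([Se]c2ccccc2)C1
F4 | step 5 | tertiary allylic alcohol, 6-silyloxy-1-methyl-4-isopropenylcyclohex-2-en-1-ol | CC(=C)[C@H]1C[C@H](O[Si](C)(C)C(C)(C)C)C(C)(O)C=C1
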